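**Retrosynthetic overview**
1. Target (oxolane O1, C2 aryl, C3 bearing C9H2OH, C4, C5; exocyclic carbinol carbon C7) ⇒ last, hydrogenolysis of two aryl benzyl ethers and fluoride removal of a C9 silyl ether.
2. Oxolane O1–C5 bond ⇒ 5-exo-tet Williamson closure of the free C2 benzylic hydroxyl onto a primary C5 sulfonate (retention at every stereocentre). The C5 and C9 carbinols are told apart through a temporary acetonide across the C5 and C7 oxygens.
3. C4–C7 bond ⇒ intermolecular aldol of the lithium enolate of a 4-substituted γ-butyrolactone with O-benzylvanillin (3,4-trans, anti carbinol).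
4. C2–C3 bond ⇒ intermolecular Evans syn-aldol of N-pent-4-enoyl-(S)-4-benzyloxazolidinone with O-benzylvanillin; the allyl group is later cut down to the lactone carbonyl.
5. Ring order: temporary γ-lactone (through its lactol) → temporary 1,3-dioxane → oxolane of the target.

Assumption and notation: the atom labels above are kept for the same atoms in every intermediate; Ar = 4-(benzyloxy)-3-methoxyphenyl, TBS = tert-butyldimethylsilyl, TBDPS = tert-butyldiphenylsilyl; compounds 1, 2 and 5 are bought.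

**Step 1**
Reactants: 1 (4S)-4-benzyl-1,3-oxazolidin-2-one; 2 pent-4-enoyl chloride
Product: 4 (4S)-4-benzyl-3-(pent-4-enoyl)-1,3-oxazolidin-2-one, via lithium oxazolidinide 3 (not isolated)
Conditions: nBuLi, THF, −78 °C; then 2, −78 → 0 °C
Reagents that add atoms: none
Why: N-acylation (nucleophilic acyl substitution) of the lithiated auxiliary by the acid chloride installs the enolisable C3–C9 unit, with no new stereocentre.

**Step 2**
Reactants: 4 (4S)-4-benzyl-3-(pent-4-enoyl)-1,3-oxazolidin-2-one; 5 4-(benzyloxy)-3-methoxybenzaldehyde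
Product: 7 syn-aldol adduct (4S)-4-benzyl-3-[(2S)-2-[(S)-Ar(hydroxy)methyl]pent-4-enoyl]-1,3-oxazolidin-2-one, via dibutylboron Z-enolate 6 (not isolated)
Conditions: Bu2BOTf, iPr2NEt, CH2Cl2, 0 °C; then 5, −78 → 0 °C; pH 7 buffer, MeOH, 30% H2O2, 0 °C
Reagents that add atoms: none
Why: Evans syn-aldol reaction, in which the Z-boron enolate reacts through a closed Zimmerman–Traxler chair on the face away from the auxiliary benzyl group, forming the C2–C3 bond and setting C2 (S) and C3 syn to it under auxiliary control.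

**Step 3**
Reactants: 7 syn-aldol adduct
Product: 8 (4S)-4-benzyl-3-[(2S)-2-[(S)-Ar(TBS-oxy)methyl]pent-4-enoyl]-1,3-oxazolidin-2-one
Conditions: TBSOTf, 2,6-lutidine, CH2Cl2, 0 °C
Reagents that add atoms: tert-butyldimethylsilyl trifluoromethanesulfonate, CC(C)(C)[Si](C)(C)OS(=O)(=O)C(F)(F)F
Why: Silyl ether formation with the reactive silyl triflate and a hindered base protects the benzylic carbinol without retro-aldol or epimerisation.

**Step 4**
Reactants: 8 silyl-protected aldol adduct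
Product: 9 (2R)-2-[(S)-Ar(TBS-oxy)methyl]pent-4-en-1-ol
Conditions: LiBH4, THF, 0 °C → rt; aq. NaOH work-up
Reagents that add atoms: none
Why: Reductive cleavage of the imide by hydride frees the C9 primary alcohol and the recoverable auxiliary, leaving the silyl ether, benzyl ether, alkene and both stereocentres untouched.

**Step 5**
Reactants: 9 (2R)-2-[(S)-Ar(TBS-oxy)methyl]pent-4-en-1-ol
Product: 12 lactol (4R)-4-[(S)-Ar(TBS-oxy)methyl]oxolan-2-ol (anomer mixture), via triol 10 (not isolated), via hydroxy aldehyde 11 (not isolated)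
Conditions: OsO4 (2 mol%), NaIO4 (4 equiv), 2,6-lutidine, 1,4-dioxane/H2O 3:1, rt
Reagents that add atoms: osmium tetroxide OsO4, O=[Os](=O)(=O)=O (oxygen carrier); sodium periodate NaIO4, [Na+].[O-]I(=O)(=O)=O (terminal oxygen source)
Why: Lemieux–Johnson oxidation (catalytic dihydroxylation, then periodate glycol cleavage) removes the terminal carbon, and the γ-hydroxy aldehyde closes spontaneously to the five-membered lactol.

**Step 6**
Reactants: 12 lactol
Product: 13 (4R)-4-[(S)-Ar(TBS-oxy)methyl]oxolan-2-one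
Conditions: nPr4N[RuO4] (5 mol%), N-methylmorpholine N-oxide, 4 Å molecular sieves, CH2Cl2, rt
Reagents that add atoms: none
Why: Ley–Griffith oxidation converts the lactol into the γ-lactone under neutral conditions that spare the silyl ether and the electron-rich arene.

**Step 7**
Reactants: 13 (4R)-4-[(S)-Ar(TBS-oxy)methyl]oxolan-2-one; 5 4-(benzyloxy)-3-methoxybenzaldehyde
Product: 15 (3S,4R)-3-[(R)-Ar(hydroxy)methyl]-4-[(S)-Ar(TBS-oxy)methyl]oxolan-2-one, via lithium enolate 14 (not isolated)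
Conditions: LiN(SiMe3)2 (1.1 equiv), THF, −78 °C; then 5, −78 °C, 1 h; AcOH quench at −78 °C; chromatography
Reagents that add atoms: none
Why: Intermolecular lactone-enolate aldol addition forms the C4–C7 bond; the aldehyde adds to the ring-fixed E-enolate on the face opposite the bulky C3 substituent (3,4-trans lactone), and the chair transition state with equatorial aryl is expected to give the anti (7R) carbinol as the major, chromatographically separable isomer.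

**Step 8**
Reactants: 15 aldol lactone
Product: 16 (2R,3R)-2-[(S)-Ar(TBS-oxy)methyl]-3-[(R)-Ar(hydroxy)methyl]butane-1,4-diol
Conditions: LiAlH4, THF, 0 °C; aq. NaOH work-up
Reagents that add atoms: none
Why: Hydride reduction of the lactone to the 1,4-diol at 0 °C is faster than retro-aldol and leaves the silyl and benzyl ethers and all four stereocentres intact.

**Step 9**
Reactants: 16 triol
Product: 17 (2R,3S)-3-Ar-2-[(4R,5R)-4-Ar-2,2-dimethyl-1,3-dioxan-5-yl]-3-(TBS-oxy)propan-1-ol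
Conditions: Me2C(OMe)2, pyridinium p-toluenesulfonate (cat.), CH2Cl2, rt
Reagents that add atoms: 2,2-dimethoxypropane, COC(C)(C)OC
Why: Thermodynamically controlled acetalisation ties up the only 1,3-diol (C5 and C7 hydroxyls) as a trans-diequatorial six-membered acetonide, so the C9 primary hydroxyl is the only one left free.

**Step 10**
Reactants: 17 acetonide
Product: 18 (1S,2R)-1-Ar-2-[(4R,5R)-4-Ar-2,2-dimethyl-1,3-dioxan-5-yl]propane-1,3-diol
Conditions: Bu4NF, THF, 0 °C → rt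
Reagents that add atoms: none
Why: Fluoride-mediated desilylation unmasks the C2 benzylic hydroxyl, while the acetonide and the benzyl ethers are inert to fluoride.

**Step 11**
Reactants: 18 diol
Product: 19 (1S,2R)-1-Ar-2-[(4R,5R)-4-Ar-2,2-dimethyl-1,3-dioxan-5-yl]-3-(TBDPS-oxy)propan-1-ol
Conditions: TBDPSCl (1.1 equiv), imidazole, CH2Cl2, 0 °C
Reagents that add atoms: tert-butyl(chloro)diphenylsilane, CC(C)(C)[Si](Cl)(c1ccccc1)c1ccccc1
Why: Sterically controlled silylation, since the bulky chlorosilane reacts with the primary C9 hydroxyl and not with the hindered secondary benzylic C2 hydroxyl.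

**Step 12**
Reactants: 19 silyl ether acetonide
Product: 20 (2R,3R)-2-[(R)-Ar(hydroxy)methyl]-3-[(S)-Ar(hydroxy)methyl]-4-(TBDPS-oxy)butan-1-ol
Conditions: AcOH/THF/H2O 3:1:1, rt
Reagents that add atoms: none
Why: Mild acid hydrolysis of the ketal releases the C5 primary and C7 secondary hydroxyls, the primary TBDPS ether and aryl benzyl ethers being stable and the acid too weak to ionise the benzylic carbinols.

**Step 13**
Reactants: 20 triol
Product: 22 (R)-Ar[(3R,4R,5S)-5-Ar-4-[(TBDPS-oxy)methyl]oxolan-3-yl]methanol, via primary tosylate 21 (not isolated)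
Conditions: TsCl (1.2 equiv), pyridine, 0 °C → rt; then 60 °C
Reagents that add atoms: none
Why: Selective sulfonylation of the only primary hydroxyl followed by intramolecular Williamson etherification (5-exo-tet SN2 at the primary C5 by the C2 hydroxyl) closes the oxolane with retention at every stereocentre, because the C7 hydroxyl could only form a four-membered ring and the C9 oxygen is silylated.

**Step 14**
Reactants: 22 silyl-protected oxolane
Product: 23 (R)-Ar[(3R,4R,5S)-5-Ar-4-(hydroxymethyl)oxolan-3-yl]methanol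
Conditions: Bu4NF, THF, rt
Reagents that add atoms: none
Why: Fluoride desilylation frees the C9 primary alcohol without touching the benzyl ethers or any stereocentre.

**Step 15**
Reactants: 23 bis(benzyl ether)
Product: 24 target
Conditions: H2 (1 atm), 10% Pd/C, EtOAc/EtOH, rt, stopped at full conversion
Reagents that add atoms: none
Why: Catalytic hydrogenolysis cleaves the two aryl benzyl ethers much faster under neutral conditions than the benzylic C7–OH or C2–O1 bonds, giving the target with all four stereocentres as set in steps 2 and 7.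

**Compound list**
1 | (4S)-4-benzyl-1,3-oxazolidin-2-one | O=C1N[C@@H](Cc2ccccc2)CO1 | starting material
2 | pent-4-enoyl chloride | C=CCCC(=O)Cl | starting material
3 | (4S)-4-benzyl-3-lithio-1,3-oxazolidin-2-one (lithium salt of 1) | [Li]N1[C@@H](Cc2ccccc2)COC1=O | intermediate
4 | (4S)-4-benzyl-3-(pent-4-enoyl)-1,3-oxazolidin-2-one | C=CCCC(=O)N1[C@@H](Cc2ccccc2)COC1=O | intermediate
5 | 4-(benzyloxy)-3-methoxybenzaldehyde | O=Cc1ccc(OCc2ccccc2)c(OC)c1 | starting material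
6 | (4S)-4-benzyl-3-[(1Z)-1-[(dibutylboranyl)oxy]penta-1,4-dien-1-yl]-1,3-oxazolidin-2-one (Z-boron enolate of 4) | C=CC/C=C(\OB(CCCC)CCCC)N1[C@@H](Cc2ccccc2)COC1=O | intermediate
7 | (4S)-4-benzyl-3-[(2S)-2-[(S)-[4-(benzyloxy)-3-methoxyphenyl](hydroxy)methyl]pent-4-enoyl]-1,3-oxazolidin-2-one | C=CC[C@H](C(=O)N1[C@@H](Cc2ccccc2)COC1=O)[C@H](O)c1ccc(OCc2ccccc2)c(OC)c1 | intermediate
8 | (4S)-4-benzyl-3-[(2S)-2-[(S)-[4-(benzyloxy)-3-methoxyphenyl][(tert-butyldimethylsilyl)oxy]methyl]pent-4-enoyl]-1,3-oxazolidin-2-one | C=CC[C@H](C(=O)N1[C@@H](Cc2ccccc2)COC1=O)[C@H](O[Si](C)(C)C(C)(C)C)c1ccc(OCc2ccccc2)c(OC)c1 | intermediate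
9 | (2R)-2-[(S)-[4-(benzyloxy)-3-methoxyphenyl][(tert-butyldimethylsilyl)oxy]methyl]pent-4-en-1-ol | C=CC[C@H](CO)[C@H](O[Si](C)(C)C(C)(C)C)c1ccc(OCc2ccccc2)c(OC)c1 | intermediate
10 | (2RS,4R)-4-[(S)-[4-(benzyloxy)-3-methoxyphenyl][(tert-butyldimethylsilyl)oxy]methyl]pentane-1,2,5-triol | OCC(O)C[C@H](CO)[C@H](O[Si](C)(C)C(C)(C)C)c1ccc(OCc2ccccc2)c(OC)c1 | intermediate
11 | (3R,4S)-4-[4-(benzyloxy)-3-methoxyphenyl]-4-[(tert-butyldimethylsilyl)oxy]-3-(hydroxymethyl)butanal | O=CC[C@H](CO)[C@H](O[Si](C)(C)C(C)(C)C)c1ccc(OCc2ccccc2)c(OC)c1 | intermediate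
12 | (2RS,4R)-4-[(S)-[4-(benzyloxy)-3-methoxyphenyl][(tert-butyldimethylsilyl)oxy]methyl]oxolan-2-ol | OC1C[C@H](CO1)[C@H](O[Si](C)(C)C(C)(C)C)c1ccc(OCc2ccccc2)c(OC)c1 | intermediate
13 | (4R)-4-[(S)-[4-(benzyloxy)-3-methoxyphenyl][(tert-butyldimethylsilyl)oxy]methyl]oxolan-2-one | O=C1C[C@H](CO1)[C@H](O[Si](C)(C)C(C)(C)C)c1ccc(OCc2ccccc2)c(OC)c1 | intermediate
14 | lithium (3R)-3-[(S)-[4-(benzyloxy)-3-methoxyphenyl][(tert-butyldimethylsilyl)oxy]methyl]-2,3-dihydrofuran-5-olate (lithium enolate of 13) | [Li]OC1=C[C@H](CO1)[C@H](O[Si](C)(C)C(C)(C)C)c1ccc(OCc2ccccc2)c(OC)c1 | intermediate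
15 | (3S,4R)-3-[(R)-[4-(benzyloxy)-3-methoxyphenyl](hydroxy)methyl]-4-[(S)-[4-(benzyloxy)-3-methoxyphenyl][(tert-butyldimethylsilyl)oxy]methyl]oxolan-2-one | O=C1OC[C@H]([C@H](O[Si](C)(C)C(C)(C)C)c2ccc(OCc3ccccc3)c(OC)c2)[C@H]1[C@@H](O)c1ccc(OCc2ccccc2)c(OC)c1 | intermediate
16 | (2R,3R)-2-[(S)-[4-(benzyloxy)-3-methoxyphenyl][(tert-butyldimethylsilyl)oxy]methyl]-3-[(R)-[4-(benzyloxy)-3-methoxyphenyl](hydroxy)methyl]butane-1,4-diol | OC[C@H]([C@H](O[Si](C)(C)C(C)(C)C)c1ccc(OCc2ccccc2)c(OC)c1)[C@H](CO)[C@@H](O)c1ccc(OCc2ccccc2)c(OC)c1 | intermediate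
17 | (2R,3S)-3-[4-(benzyloxy)-3-methoxyphenyl]-2-[(4R,5R)-4-[4-(benzyloxy)-3-methoxyphenyl]-2,2-dimethyl-1,3-dioxan-5-yl]-3-[(tert-butyldimethylsilyl)oxy]propan-1-ol | OC[C@H]([C@H](O[Si](C)(C)C(C)(C)C)c1ccc(OCc2ccccc2)c(OC)c1)[C@@H]1COC(C)(C)O[C@H]1c3ccc(OCc4ccccc4)c(OC)c3 | intermediate
18 | (1S,2R)-1-[4-(benzyloxy)-3-methoxyphenyl]-2-[(4R,5R)-4-[4-(benzyloxy)-3-methoxyphenyl]-2,2-dimethyl-1,3-dioxan-5-yl]propane-1,3-diol | OC[C@H]([C@H](O)c1ccc(OCc2ccccc2)c(OC)c1)[C@@H]1COC(C)(C)O[C@H]1c3ccc(OCc4ccccc4)c(OC)c3 | intermediate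
19 | (1S,2R)-1-[4-(benzyloxy)-3-methoxyphenyl]-2-[(4R,5R)-4-[4-(benzyloxy)-3-methoxyphenyl]-2,2-dimethyl-1,3-dioxan-5-yl]-3-[(tert-butyldiphenylsilyl)oxy]propan-1-ol | CC(C)(C)[Si](c1ccccc1)(c1ccccc1)OC[C@H]([C@H](O)c1ccc(OCc2ccccc2)c(OC)c1)[C@@H]1COC(C)(C)O[C@H]1c3ccc(OCc4ccccc4)c(OC)c3 | intermediate
20 | (2R,3R)-2-[(R)-[4-(benzyloxy)-3-methoxyphenyl](hydroxy)methyl]-3-[(S)-[4-(benzyloxy)-3-methoxyphenyl](hydroxy)methyl]-4-[(tert-butyldiphenylsilyl)oxy]butan-1-ol | CC(C)(C)[Si](c1ccccc1)(c1ccccc1)OC[C@H]([C@H](O)c1ccc(OCc2ccccc2)c(OC)c1)[C@H](CO)[C@@H](O)c1ccc(OCc2ccccc2)c(OC)c1 | intermediate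
21 | (2R,3R)-2-[(R)-[4-(benzyloxy)-3-methoxyphenyl](hydroxy)methyl]-3-[(S)-[4-(benzyloxy)-3-methoxyphenyl](hydroxy)methyl]-4-[(tert-butyldiphenylsilyl)oxy]butyl 4-methylbenzenesulfonate | CC(C)(C)[Si](c1ccccc1)(c1ccccc1)OC[C@H]([C@H](O)c1ccc(OCc2ccccc2)c(OC)c1)[C@H](COS(=O)(=O)c1ccc(C)cc1)[C@@H](O)c1ccc(OCc2ccccc2)c(OC)c1 | intermediate
22 | (R)-[4-(benzyloxy)-3-methoxyphenyl][(3R,4R,5S)-5-[4-(benzyloxy)-3-methoxyphenyl]-4-{[(tert-butyldiphenylsilyl)oxy]methyl}oxolan-3-yl]methanol | COc1cc([C@H]2OC[C@H]([C@@H](O)c3ccc(OCc4ccccc4)c(OC)c3)[C@@H]2CO[Si](c3ccccc3)(c3ccccc3)C(C)(C)C)ccc1OCc1ccccc1 | intermediate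
23 | (R)-[4-(benzyloxy)-3-methoxyphenyl][(3R,4R,5S)-5-[4-(benzyloxy)-3-methoxyphenyl]-4-(hydroxymethyl)oxolan-3-yl]methanol | COc1cc([C@H]2OC[C@H]([C@@H](O)c3ccc(OCc4ccccc4)c(OC)c3)[C@@H]2CO)ccc1OCc1ccccc1 | intermediate
24 | (R)-(4-hydroxy-3-methoxyphenyl)[(3R,4R,5S)-5-(4-hydroxy-3-methoxyphenyl)-4-(hydroxymethyl)oxolan-3-yl]methanol | COc1cc([C@H]2OC[C@H]([C@@H](O)c3ccc(O)c(OC)c3)[C@@H]2CO)ccc1O | target

**Totals**
Total step count: 15.
Longest linear sequence: 15 steps (1 → 24; aldehyde 5 enters in steps 2 and 7).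

**Steps most likely to fail, with fallbacks**

Step 4 (LiBH4 cleavage of the hindered, α-branched imide 8 can instead open the oxazolidinone ring). The fallback sets out from 7 and comes back to the route at 9. Compound 7 is transamidated with MeNHOMe·HCl and AlMe3 (CH2Cl2, 0 °C) to the Weinreb amide (2S)-2-[(S)-Ar(hydroxy)methyl]-N-methoxy-N-methylpent-4-enamide F1. This is silylated (TBSOTf, 2,6-lutidine) to (2S)-2-[(S)-Ar(TBS-oxy)methyl]-N-methoxy-N-methylpent-4-enamide F2. Reduction with iBu2AlH (THF, −78 °C) gives the aldehyde (2S)-2-[(S)-Ar(TBS-oxy)methyl]pent-4-enal F3, which is reduced at once with NaBH4 (MeOH, 0 °C) to 9.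

Step 7 (the trans relationship is secure, but the anti/syn ratio at C7 of a lithium lactone enolate aldol may be modest). The fallback sets out from 13 and comes back at 15. The enolate of 13 (2.1 equiv LiN(SiMe3)2, THF, −78 °C) is C-acylated with 4-(benzyloxy)-3-methoxybenzoyl chloride in a crossed Claisen condensation, giving the trans β-keto lactone (3S,4R)-3-[4-(benzyloxy)-3-methoxybenzoyl]-4-[(S)-Ar(TBS-oxy)methyl]oxolan-2-one F4. Its aryl ketone is then reduced under catalyst control by asymmetric transfer hydrogenation (RuCl[(R,R)-TsDPEN](p-cymene), HCO2H/Et3N, rt). The (R,R) catalyst should give the 7R carbinol 15, while C4 stays in its thermodynamically preferred trans arrangement.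

Step 13 (tosylation must pick the primary hydroxyl of a triol that also carries two ionisable, electron-rich benzylic hydroxyls). The fallback sets out from 17 and comes back at 24; here the C2 oxygen stays silylated until the leaving group is in place.
- The free C9 hydroxyl of 17 is benzylated under neutral conditions (2-benzyloxy-1-methylpyridinium trifluoromethanesulfonate, MgO, PhCF3, 83 °C) to tert-butyl{(1S,2R)-3-(benzyloxy)-1-Ar-2-[(4R,5R)-4-Ar-2,2-dimethyl-1,3-dioxan-5-yl]propoxy}dimethylsilane F5.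
- Aqueous AcOH removes the acetonide to give (1R,2R)-1-Ar-2-[(2R,3S)-1-(benzyloxy)-3-Ar-3-(TBS-oxy)propan-2-yl]propane-1,3-diol F6.
- The only primary hydroxyl is mesylated (MsCl, 2,4,6-collidine, CH2Cl2, −20 °C) to (2R,3R)-4-(benzyloxy)-2-[(R)-Ar(hydroxy)methyl]-3-[(S)-Ar(TBS-oxy)methyl]butyl methanesulfonate F7.
- Bu4NF in THF cleaves the silyl ether, and the released C2 alkoxide displaces the neighbouring mesylate to give (R)-Ar[(3R,4R,5S)-5-Ar-4-[(benzyloxy)methyl]oxolan-3-yl]methanol F8.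
- Hydrogenolysis of all three benzyl ethers (H2, Pd(OH)2/C, EtOAc/EtOH) gives 24.

**Further compounds**
F1 | step 4 | (2S)-2-[(S)-[4-(benzyloxy)-3-methoxyphenyl](hydroxy)methyl]-N-methoxy-N-methylpent-4-enamide | C=CC[C@H](C(=O)N(C)OC)[C@H](O)c1ccc(OCc2ccccc2)c(OC)c1
F2 | step 4 | (2S)-2-[(S)-[4-(benzyloxy)-3-methoxyphenyl][(tert-butyldimethylsilyl)oxy]methyl]-N-methoxy-N-methylpent-4-enamide | C=CC[C@H](C(=O)N(C)OC)[C@H](O[Si](C)(C)C(C)(C)C)c1ccc(OCc2ccccc2)c(OC)c1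
F3 | step 4 | (2S)-2-[(S)-[4-(benzyloxy)-3-methoxyphenyl][(tert-butyldimethylsilyl)oxy]methyl]pent-4-enal | C=CC[C@H](C=O)[C@H](O[Si](C)(C)C(C)(C)C)c1ccc(OCc2ccccc2)c(OC)c1
F4 | step 7 | (3S,4R)-3-[4-(benzyloxy)-3-methoxybenzoyl]-4-[(S)-[4-(benzyloxy)-3-methoxyphenyl][(tert-butyldimethylsilyl)oxy]methyl]oxolan-2-one | O=C1OC[C@H]([C@H](O[Si](C)(C)C(C)(C)C)c2ccc(OCc3ccccc3)c(OC)c2)[C@H]1C(=O)c1ccc(OCc2ccccc2)c(OC)c1
F5 | step 13 | tert-butyl{(1S,2R)-3-(benzyloxy)-1-[4-(benzyloxy)-3-methoxyphenyl]-2-[(4R,5R)-4-[4-(benzyloxy)-3-methoxyphenyl]-2,2-dimethyl-1,3-dioxan-5-yl]propoxy}dimethylsilane | c1ccccc1COC[C@H]([C@H](O[Si](C)(C)C(C)(C)C)c1ccc(OCc2ccccc2)c(OC)c1)[C@@H]1COC(C)(C)O[C@H]1c3ccc(OCc4ccccc4)c(OC)c3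
F6 | step 13 | (1R,2R)-1-[4-(benzyloxy)-3-methoxyphenyl]-2-[(2R,3S)-1-(benzyloxy)-3-[4-(benzyloxy)-3-methoxyphenyl]-3-[(tert-butyldimethylsilyl)oxy]propan-2-yl]propane-1,3-diol | c1ccccc1COC[C@H]([C@H](O[Si](C)(C)C(C)(C)C)c1ccc(OCc2ccccc2)c(OC)c1)[C@H](CO)[C@@H](O)c1ccc(OCc2ccccc2)c(OC)c1
F7 | step 13 | (2R,3R)-4-(benzyloxy)-2-[(R)-[4-(benzyloxy)-3-methoxyphenyl](hydroxy)methyl]-3-[(S)-[4-(benzyloxy)-3-methoxyphenyl][(tert-butyldimethylsilyl)oxy]methyl]butyl methanesulfonate | c1ccccc1COC[C@H]([C@H](O[Si](C)(C)C(C)(C)C)c1ccc(OCc2ccccc2)c(OC)c1)[C@H](COS(C)(=O)=O)[C@@H](O)c1ccc(OCc2ccccc2)c(OC)c1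
F8 | step 13 | (R)-[4-(benzyloxy)-3-methoxyphenyl][(3R,4R,5S)-5-[4-(benzyloxy)-3-methoxyphenyl]-4-[(benzyloxy)methyl]oxolan-3-yl]methanol | COc1cc([C@H]2OC[C@H]([C@@H](O)c3ccc(OCc4ccccc4)c(OC)c3)[C@@H]2COCc3ccccc3)ccc1OCc1ccccc1
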